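**Retrosynthetic overview**
- Target ⇐ Knoevenagel–Doebner condensation of a benzodioxane-6-carbaldehyde with malonic acid, then removal of an O-allyl group; the aldehyde ⇐ the aryl nitrile.
- The 1,4-dioxane ring is the only ring made (both benzene rings are bought). It is closed by intramolecular SNAr of the benzylic alkoxide on a C–F bond para to the nitrile, with the primary OH masked as a trityl ether and retention at both stereocentres.
- The threo-(1R,2R)-2-aryloxy-1-arylpropane-1,3-diol ⇐ reductive removal of the auxiliary from a syn-aldol adduct.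
- Key C–C bond (future C2–C3): Evans boron aldol of an N-(aryloxyacetyl)-(S)-4-benzyloxazolidinone with O-allylvanillin, which sets both stereocentres at once.
- Building blocks: vanillin, 4-fluoro-3-hydroxybenzonitrile, tert-butyl bromoacetate, (S)-4-benzyl-2-oxazolidinone, malonic acid.

Assumption: the SMILES is read as the (2R,3R)-trans-benzodioxane whose ring oxygen on the aryl-bearing carbon is para to the propenoic acid chain; all named building blocks are taken as purchasable.

**Route**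

Step 1
Reactants: 1 vanillin
Product: 2 4-allyloxy-3-methoxybenzaldehyde
Conditions: allyl bromide, K2CO3, acetone, reflux
Reagents that add atoms: allyl bromide, C=CCBr
Why: Williamson ether synthesis of the phenoxide with a reactive allylic bromide gives an ether that survives the later Lewis-acid, hydride and base steps and can be removed last under neutral conditions.

Step 2
Reactants: 3 4-fluoro-3-hydroxybenzonitrile; 4 tert-butyl bromoacetate
Product: 5 tert-butyl 2-(5-cyano-2-fluorophenoxy)acetate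
Conditions: K2CO3, MeCN, 50 °C
Reagents that add atoms: none
Why: Williamson O-alkylation by the α-bromo ester is far faster at 50 °C than any attack of the phenoxide on the C–F bond of a second molecule.

Step 3
Reactants: 5 tert-butyl 2-(5-cyano-2-fluorophenoxy)acetate
Product: 6 2-(5-cyano-2-fluorophenoxy)acetic acid
Conditions: TFA, CH2Cl2, rt
Reagents that add atoms: none
Why: Acidolysis of the tert-butyl ester (loss of 2-methylpropene) frees the acid without hydroxide, so the nitrile and the activated C–F bond are untouched.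

Step 4
Reactants: 6 2-(5-cyano-2-fluorophenoxy)acetic acid; 7 (4S)-4-benzyl-1,3-oxazolidin-2-one
Product: 9 (4S)-4-benzyl-3-[2-(5-cyano-2-fluorophenoxy)acetyl]-1,3-oxazolidin-2-one, via mixed pivalic anhydride 8 (not isolated)
Conditions: PivCl, Et3N, THF, −20 °C; then LiCl, 7, −20 °C → rt
Reagents that add atoms: none
Why: N-acylation through a mixed anhydride, in which the LiCl-activated oxazolidinone attacks the less hindered and more electrophilic aryloxyacetyl carbonyl.

Step 5
Reactants: 9 (4S)-4-benzyl-3-[2-(5-cyano-2-fluorophenoxy)acetyl]-1,3-oxazolidin-2-one; 2 4-allyloxy-3-methoxybenzaldehyde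
Product: 12 (4S)-4-benzyl-3-[(2S,3R)-3-(4-allyloxy-3-methoxyphenyl)-2-(5-cyano-2-fluorophenoxy)-3-hydroxypropanoyl]-1,3-oxazolidin-2-one, via Z-dibutylboron enolate 10 (not isolated), via dibutylboron aldolate 11 (not isolated)
Conditions: Bu2BOTf (1.2 equiv), iPr2NEt (1.4 equiv), CH2Cl2, −78 → 0 °C; then 2, −78 → 0 °C; then aq. KH2PO4/K2HPO4 (pH 7), MeOH, 30% H2O2, 0 °C
Reagents that add atoms: none
Why: Evans syn-aldol reaction, in which the Z-boron enolate reacts through a closed Zimmerman–Traxler chair on the face away from the benzyl group, fixing the syn (2S,3R) relationship and the absolute configuration of both new stereocentres in one C–C bond formation.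

Step 6
Reactants: 12 (4S)-4-benzyl-3-[(2S,3R)-3-(4-allyloxy-3-methoxyphenyl)-2-(5-cyano-2-fluorophenoxy)-3-hydroxypropanoyl]-1,3-oxazolidin-2-one
Product: 14 3-{[(1R,2R)-1-(4-allyloxy-3-methoxyphenyl)-1,3-dihydroxypropan-2-yl]oxy}-4-fluorobenzonitrile, via hydroxy aldehyde 13 (not isolated)
Conditions: NaBH4, THF/H2O (4:1), 0 °C → rt
Reagents that add atoms: none
Why: Reductive cleavage of the N-acyl oxazolidinone by hydride attack at the exocyclic carbonyl gives the threo 1,3-diol and returns the auxiliary, while the aryl nitrile, aryl fluoride, allyl ether and both stereocentres are unaffected.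

Step 7
Reactants: 14 3-{[(1R,2R)-1-(4-allyloxy-3-methoxyphenyl)-1,3-dihydroxypropan-2-yl]oxy}-4-fluorobenzonitrile
Product: 15 3-{[(1R,2R)-1-(4-allyloxy-3-methoxyphenyl)-1-hydroxy-3-(trityloxy)propan-2-yl]oxy}-4-fluorobenzonitrile
Conditions: TrCl, Et3N, DMAP (cat.), CH2Cl2, rt
Reagents that add atoms: trityl chloride, ClC(c1ccccc1)(c1ccccc1)c1ccccc1
Why: Sterically controlled tritylation takes only the primary hydroxyl, and the non-migrating trityl ether leaves the benzylic hydroxyl as the sole nucleophile for ring closure.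

Step 8
Reactants: 15 3-{[(1R,2R)-1-(4-allyloxy-3-methoxyphenyl)-1-hydroxy-3-(trityloxy)propan-2-yl]oxy}-4-fluorobenzonitrile
Product: 16 (2R,3R)-2-(4-allyloxy-3-methoxyphenyl)-3-(trityloxymethyl)-2,3-dihydro-1,4-benzodioxine-6-carbonitrile
Conditions: NaH (1.3 equiv), THF/DMF (4:1), 0 °C → rt
Reagents that add atoms: none
Why: Intramolecular SNAr (addition–elimination) of the benzylic alkoxide at the C–F carbon para to the nitrile closes the six-membered ring without breaking a bond at either stereocentre, so the threo (1R,2R) diol becomes the trans (2R,3R) dioxane.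

Step 9
Reactants: 16 (2R,3R)-2-(4-allyloxy-3-methoxyphenyl)-3-(trityloxymethyl)-2,3-dihydro-1,4-benzodioxine-6-carbonitrile
Product: 17 (2R,3R)-2-(4-allyloxy-3-methoxyphenyl)-3-(hydroxymethyl)-2,3-dihydro-1,4-benzodioxine-6-carbonitrile
Conditions: CSA (0.2 equiv), MeOH/CH2Cl2 (1:1), rt
Reagents that add atoms: none
Why: Acid-catalysed SN1 methanolysis of the trityl ether occurs under conditions mild enough to leave the benzylic aryl ether of the dioxane, the allyl ether and the nitrile intact.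

Step 10
Reactants: 17 (2R,3R)-2-(4-allyloxy-3-methoxyphenyl)-3-(hydroxymethyl)-2,3-dihydro-1,4-benzodioxine-6-carbonitrile
Product: 19 (2R,3R)-2-(4-allyloxy-3-methoxyphenyl)-3-(hydroxymethyl)-2,3-dihydro-1,4-benzodioxine-6-carbaldehyde, via N-aluminio imine 18 (not isolated)
Conditions: iBu2AlH (3 equiv), CH2Cl2, −78 → 0 °C; then aq. potassium sodium tartrate, then 10% aq. citric acid, rt
Reagents that add atoms: water, O
Why: Partial reduction of the nitrile, in which one equivalent of hydride is consumed by the hydroxyl and a single hydride adds to the nitrile to give an N-aluminio imine that resists further reduction and is hydrolysed to the aldehyde on work-up.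

Step 11
Reactants: 19 (2R,3R)-2-(4-allyloxy-3-methoxyphenyl)-3-(hydroxymethyl)-2,3-dihydro-1,4-benzodioxine-6-carbaldehyde; 20 malonic acid
Product: 22 (2E)-3-[(2R,3R)-2-(4-allyloxy-3-methoxyphenyl)-3-(hydroxymethyl)-2,3-dihydro-1,4-benzodioxin-6-yl]prop-2-enoic acid, via arylidenemalonic acid 21 (not isolated)
Conditions: pyridine, piperidine (cat.), 90 °C; then aq. HCl
Reagents that add atoms: none
Why: Knoevenagel–Doebner condensation (aldol-type condensation followed by decarboxylation in pyridine) gives the free cinnamic acid directly and with E geometry under thermodynamic control.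

Step 12
Reactants: 22 (2E)-3-[(2R,3R)-2-(4-allyloxy-3-methoxyphenyl)-3-(hydroxymethyl)-2,3-dihydro-1,4-benzodioxin-6-yl]prop-2-enoic acid
Product: 23 (2E)-3-[(2R,3R)-2-(4-hydroxy-3-methoxyphenyl)-3-(hydroxymethyl)-2,3-dihydro-1,4-benzodioxin-6-yl]prop-2-enoic acid (CNP0187155.2)
Conditions: Pd(PPh3)4 (5 mol %), morpholine (5 equiv), THF, rt; then dilute aq. HCl to pH 3
Reagents that add atoms: none
Why: Tsuji–Trost deallylation, in which zerovalent palladium ionises the allyl aryl ether to a π-allyl complex that morpholine captures, frees the phenol at room temperature without touching the alkene, the acid or the stereocentres.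

**Compound list**

1 | vanillin (4-hydroxy-3-methoxybenzaldehyde) | COc1cc(C=O)ccc1O | starting material
2 | 4-allyloxy-3-methoxybenzaldehyde | C=CCOc1ccc(C=O)cc1OC | intermediate
3 | 4-fluoro-3-hydroxybenzonitrile | N#Cc1ccc(F)c(O)c1 | starting material
4 | tert-butyl bromoacetate | CC(C)(C)OC(=O)CBr | starting material
5 | tert-butyl 2-(5-cyano-2-fluorophenoxy)acetate | CC(C)(C)OC(=O)COc1cc(C#N)ccc1F | intermediate
6 | 2-(5-cyano-2-fluorophenoxy)acetic acid | OC(=O)COc1cc(C#N)ccc1F | intermediate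
7 | (4S)-4-benzyl-1,3-oxazolidin-2-one | O=C1OC[C@H](Cc2ccccc2)N1 | starting material
8 | 2-(5-cyano-2-fluorophenoxy)acetic pivalic anhydride (not isolated) | CC(C)(C)C(=O)OC(=O)COc1cc(C#N)ccc1F | intermediate
9 | (4S)-4-benzyl-3-[2-(5-cyano-2-fluorophenoxy)acetyl]-1,3-oxazolidin-2-one | O=C1OC[C@H](Cc2ccccc2)N1C(=O)COc1cc(C#N)ccc1F | intermediate
10 | (4S)-4-benzyl-3-[(Z)-2-(5-cyano-2-fluorophenoxy)-1-(dibutylboranyloxy)ethenyl]-1,3-oxazolidin-2-one (not isolated) | CCCCB(CCCC)O/C(=C\Oc1cc(C#N)ccc1F)N1C(=O)OC[C@@H]1Cc1ccccc1 | intermediate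
11 | O-dibutylboranyl derivative of 12 at the (3R)-oxygen (not isolated) | O=C1OC[C@H](Cc2ccccc2)N1C(=O)[C@@H](Oc1cc(C#N)ccc1F)[C@H](OB(CCCC)CCCC)c1ccc(OCC=C)c(OC)c1 | intermediate
12 | (4S)-4-benzyl-3-[(2S,3R)-3-(4-allyloxy-3-methoxyphenyl)-2-(5-cyano-2-fluorophenoxy)-3-hydroxypropanoyl]-1,3-oxazolidin-2-one | O=C1OC[C@H](Cc2ccccc2)N1C(=O)[C@@H](Oc1cc(C#N)ccc1F)[C@H](O)c1ccc(OCC=C)c(OC)c1 | intermediate
13 | (2S,3R)-3-(4-allyloxy-3-methoxyphenyl)-2-(5-cyano-2-fluorophenoxy)-3-hydroxypropanal (not isolated) | O=C[C@@H](Oc1cc(C#N)ccc1F)[C@H](O)c1ccc(OCC=C)c(OC)c1 | intermediate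
14 | 3-{[(1R,2R)-1-(4-allyloxy-3-methoxyphenyl)-1,3-dihydroxypropan-2-yl]oxy}-4-fluorobenzonitrile | OC[C@@H](Oc1cc(C#N)ccc1F)[C@H](O)c1ccc(OCC=C)c(OC)c1 | intermediate
15 | 3-{[(1R,2R)-1-(4-allyloxy-3-methoxyphenyl)-1-hydroxy-3-(trityloxy)propan-2-yl]oxy}-4-fluorobenzonitrile | c1ccccc1C(c1ccccc1)(c1ccccc1)OC[C@@H](Oc1cc(C#N)ccc1F)[C@H](O)c1ccc(OCC=C)c(OC)c1 | intermediate
16 | (2R,3R)-2-(4-allyloxy-3-methoxyphenyl)-3-(trityloxymethyl)-2,3-dihydro-1,4-benzodioxine-6-carbonitrile | C=CCOc1ccc([C@H]2Oc3ccc(C#N)cc3O[C@@H]2COC(c4ccccc4)(c4ccccc4)c4ccccc4)cc1OC | intermediate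
17 | (2R,3R)-2-(4-allyloxy-3-methoxyphenyl)-3-(hydroxymethyl)-2,3-dihydro-1,4-benzodioxine-6-carbonitrile | C=CCOc1ccc([C@H]2Oc3ccc(C#N)cc3O[C@@H]2CO)cc1OC | intermediate
18 | N,O-bis(diisobutylaluminio) aldimine of 19: 6-CH=N–Al(iBu)2 and 3-CH2O–Al(iBu)2 on the (2R,3R)-benzodioxane (not isolated) | C=CCOc1ccc([C@H]2Oc3ccc(C=N[Al](CC(C)C)CC(C)C)cc3O[C@@H]2CO[Al](CC(C)C)CC(C)C)cc1OC | intermediate
19 | (2R,3R)-2-(4-allyloxy-3-methoxyphenyl)-3-(hydroxymethyl)-2,3-dihydro-1,4-benzodioxine-6-carbaldehyde | C=CCOc1ccc([C@H]2Oc3ccc(C=O)cc3O[C@@H]2CO)cc1OC | intermediate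
20 | malonic acid | OC(=O)CC(=O)O | starting material
21 | 2-{[(2R,3R)-2-(4-allyloxy-3-methoxyphenyl)-3-(hydroxymethyl)-2,3-dihydro-1,4-benzodioxin-6-yl]methylidene}propanedioic acid (not isolated) | C=CCOc1ccc([C@H]2Oc3ccc(C=C(C(=O)O)C(=O)O)cc3O[C@@H]2CO)cc1OC | intermediate
22 | (2E)-3-[(2R,3R)-2-(4-allyloxy-3-methoxyphenyl)-3-(hydroxymethyl)-2,3-dihydro-1,4-benzodioxin-6-yl]prop-2-enoic acid | C=CCOc1ccc([C@H]2Oc3ccc(/C=C/C(=O)O)cc3O[C@@H]2CO)cc1OC | intermediate
23 | (2E)-3-[(2R,3R)-2-(4-hydroxy-3-methoxyphenyl)-3-(hydroxymethyl)-2,3-dihydro-1,4-benzodioxin-6-yl]prop-2-enoic acid | COc1cc([C@H]2Oc3ccc(/C=C/C(=O)O)cc3O[C@@H]2CO)ccc1O | target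

**Summary**

Total steps: 12. Longest linear sequence: 11 steps (steps 2 to 12, from 3 to 23); step 1 is a one-step side branch.

**Steps most likely to fail, with fallbacks**

Step 5 (aldol). The nitrile can tie up part of the boron triflate, the electron-rich aldehyde is a slow acceptor, and facial control for aryloxyacetyl enolates is less documented than for propionates. The fallback sets out from 6 and comes back at 14. Acid 6 is coupled with (4S)-4-benzyl-1,3-thiazolidine-2-thione (EDC·HCl, DMAP, CH2Cl2, rt) to give (4S)-4-benzyl-3-[2-(5-cyano-2-fluorophenoxy)acetyl]-1,3-thiazolidine-2-thione F1. Soft enolisation with TiCl4, iPr2NEt and N-methyl-2-pyrrolidinone in CH2Cl2, then addition of 2 at −78 → 0 °C, is a chlorotitanium-enolate aldol through an open-coordination chair. It should give the same syn adduct, (4S)-4-benzyl-3-[(2S,3R)-3-(4-allyloxy-3-methoxyphenyl)-2-(5-cyano-2-fluorophenoxy)-3-hydroxypropanoyl]-1,3-thiazolidine-2-thione F2. The very labile thione auxiliary is then removed with NaBH4 in THF/EtOH at 0 °C to return diol 14.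

Step 8 (ring closure). The ortho-alkoxy group lowers the electrophilicity of the C–F carbon, and the alkoxide sits next to a bulky trityloxymethyl group, so the SNAr may stall or give base-derived by-products. The fallback replaces it by a copper-catalysed Ullmann-type etherification on the bromo series. It sets out from 4 and comes back at 16.
- Commercial 4-bromo-3-hydroxybenzonitrile is alkylated with 4 (K2CO3, MeCN) to give tert-butyl 2-(2-bromo-5-cyanophenoxy)acetate F3.
- The operations of steps 3 to 7 are repeated unchanged. They give in turn 2-(2-bromo-5-cyanophenoxy)acetic acid F4, then (4S)-4-benzyl-3-[2-(2-bromo-5-cyanophenoxy)acetyl]-1,3-oxazolidin-2-one F5, then the syn-aldol adduct (4S)-4-benzyl-3-[(2S,3R)-3-(4-allyloxy-3-methoxyphenyl)-2-(2-bromo-5-cyanophenoxy)-3-hydroxypropanoyl]-1,3-oxazolidin-2-one F6.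
- Reduction and tritylation then give 3-{[(1R,2R)-1-(4-allyloxy-3-methoxyphenyl)-1,3-dihydroxypropan-2-yl]oxy}-4-bromobenzonitrile F7 and 3-{[(1R,2R)-1-(4-allyloxy-3-methoxyphenyl)-1-hydroxy-3-(trityloxy)propan-2-yl]oxy}-4-bromobenzonitrile F8.
- F8 is cyclised with CuI (10 mol %), 3,4,7,8-tetramethyl-1,10-phenanthroline (20 mol %) and Cs2CO3 in toluene at 110 °C. This intramolecular O-arylation also breaks no bond at a stereocentre and delivers 16.

Step 9 (detritylation). The C2–O1 bond of 16 is a p-alkoxybenzyl ether of a cyanophenol, so acid could ionise it and cause C2 epimerisation or ring-opening methanolysis. The fallback uses a fluoride-labile silyl ether instead of the acid-labile trityl ether. It sets out from 14 and comes back at 17. Diol 14 is silylated at the primary hydroxyl (TBDPSCl, imidazole, DMF, 0 °C) to give 3-{[(1R,2R)-1-(4-allyloxy-3-methoxyphenyl)-3-(tert-butyldiphenylsilyloxy)-1-hydroxypropan-2-yl]oxy}-4-fluorobenzonitrile F9. SNAr closure with Cs2CO3 in DMF at 50 °C, a weaker base chosen to suppress silyl migration, gives (2R,3R)-2-(4-allyloxy-3-methoxyphenyl)-3-[(tert-butyldiphenylsilyloxy)methyl]-2,3-dihydro-1,4-benzodioxine-6-carbonitrile F10. Bu4NF buffered with AcOH in THF at rt then gives 17 without any acid exposure.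

**Further compounds**

F1 | step 5 | (4S)-4-benzyl-3-[2-(5-cyano-2-fluorophenoxy)acetyl]-1,3-thiazolidine-2-thione | S=C1SC[C@H](Cc2ccccc2)N1C(=O)COc1cc(C#N)ccc1F
F2 | step 5 | (4S)-4-benzyl-3-[(2S,3R)-3-(4-allyloxy-3-methoxyphenyl)-2-(5-cyano-2-fluorophenoxy)-3-hydroxypropanoyl]-1,3-thiazolidine-2-thione | S=C1SC[C@H](Cc2ccccc2)N1C(=O)[C@@H](Oc1cc(C#N)ccc1F)[C@H](O)c1ccc(OCC=C)c(OC)c1
F3 | step 8 | tert-butyl 2-(2-bromo-5-cyanophenoxy)acetate | CC(C)(C)OC(=O)COc1cc(C#N)ccc1Br
F4 | step 8 | 2-(2-bromo-5-cyanophenoxy)acetic acid | OC(=O)COc1cc(C#N)ccc1Br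
F5 | step 8 | (4S)-4-benzyl-3-[2-(2-bromo-5-cyanophenoxy)acetyl]-1,3-oxazolidin-2-one | O=C1OC[C@H](Cc2ccccc2)N1C(=O)COc1cc(C#N)ccc1Br
F6 | step 8 | (4S)-4-benzyl-3-[(2S,3R)-3-(4-allyloxy-3-methoxyphenyl)-2-(2-bromo-5-cyanophenoxy)-3-hydroxypropanoyl]-1,3-oxazolidin-2-one | O=C1OC[C@H](Cc2ccccc2)N1C(=O)[C@@H](Oc1cc(C#N)ccc1Br)[C@H](O)c1ccc(OCC=C)c(OC)c1
F7 | step 8 | 3-{[(1R,2R)-1-(4-allyloxy-3-methoxyphenyl)-1,3-dihydroxypropan-2-yl]oxy}-4-bromobenzonitrile | OC[C@@H](Oc1cc(C#N)ccc1Br)[C@H](O)c1ccc(OCC=C)c(OC)c1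
F8 | step 8 | 3-{[(1R,2R)-1-(4-allyloxy-3-methoxyphenyl)-1-hydroxy-3-(trityloxy)propan-2-yl]oxy}-4-bromobenzonitrile | c1ccccc1C(c1ccccc1)(c1ccccc1)OC[C@@H](Oc1cc(C#N)ccc1Br)[C@H](O)c1ccc(OCC=C)c(OC)c1
F9 | step 9 | 3-{[(1R,2R)-1-(4-allyloxy-3-methoxyphenyl)-3-(tert-butyldiphenylsilyloxy)-1-hydroxypropan-2-yl]oxy}-4-fluorobenzonitrile | CC(C)(C)[Si](c1ccccc1)(c1ccccc1)OC[C@@H](Oc1cc(C#N)ccc1F)[C@H](O)c1ccc(OCC=C)c(OC)c1
F10 | step 9 | (2R,3R)-2-(4-allyloxy-3-methoxyphenyl)-3-[(tert-butyldiphenylsilyloxy)methyl]-2,3-dihydro-1,4-benzodioxine-6-carbonitrile | C=CCOc1ccc([C@H]2Oc3ccc(C#N)cc3O[C@@H]2CO[Si](c4ccccc4)(c4ccccc4)C(C)(C)C)cc1OC
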